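Start with the sign. You want to know which of isomer of the product A and target leads this flask at 4.0 min, so measure from the symmetric case: a tie, with a ratio of one.

| flask | substrate | partner | free catalyst | remark | time |
|---|---|---|---|---|---|
| delta | 0.050 M | 0.065 M | 19 µM | run made earlier |  |
| theta | 0.050 M | 0.065 M | 28 µM | run made earlier |  |
| eta | 0.050 M | 0.098 M | 38 µM | run made earlier |  |
| flask | 0.050 M | 0.0650 M | 38 µM |  | 4.0 min |

- delta (time / min: isomer of the product A / %, target / %): 0.333: 5, 16; 1.00: 12, 19; 2.00: 15, 19; 3.00: 18, 17; 4.00: 25, 14
- theta (time / min: isomer of the product A / %, target / %): 0.333: 6, 14; 1.00: 12, 18; 2.00: 16, 19; 3.00: 21, 14; 4.00: 29, 17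
- eta (time / min: isomer of the product A / %, target / %): 0.333: 8, 18; 0.667: 11, 25; 1.00: 16, 25; 2.00: 23, 22; 4.00: 29, 18

(each reading ± 2 percentage points)

- the numbers in the tables scatter by 2 percentage points (one standard deviation)
- a reading or a percentage of target counts all its forms, free or not

* ratio of isomer of the product A to target at 0.80 s
* ratio of isomer of the product A to target at 15 s
* ratio of isomer of the product A to target at 4.0 min
* which of isomer of the product A and target there is more of at 4.0 min

Take the margin, the natural logarithm of isomer of the product A over target at the last reading, whose zero is that tie. Eta reads 0.477 and theta 0.534, both above zero. But this flask has eta's free catalyst and theta's partner, so you must carry a margin across a change of [partner]. I read −0.139 for the slope: the change of margin per unit of ln[partner] between theta and eta, an apparent order of the ratio in partner. Its own zero means no net change of margin between those runs. It is a weak reading, because one scatter step on eta's target moves the margin by 0.111, more than the 0.0570 between the runs. It also lumps in the change of free catalyst between them. Carried from eta to this flask's partner, it gives a margin of 0.534, which is theta's by construction, so this estimate stands on a run with less free catalyst than this flask. That is a ratio of 1.71, with isomer of the product A ahead.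

The forecast, which speaks of “a small direct parallel route to the isomer, plus later conversion of target to isomer”, gives 0.25, 0.33 and 1.9 at the three times, with isomer of the product A leading. Its last ratio is higher than mine.

The flask gives 0.153, 0.352 and 1.69, with isomer of the product A ahead, 26.2 % against 15.5 % of target. Its margin is 0.525.

    target ⇌ isomer of the product B (K = 1.25, k = 0.0488 s⁻¹)
    substrate + partner ⇌ target (K = 11.0 L mol⁻¹, k = 0.301 L mol⁻¹ s⁻¹)
    substrate + partner ⇌ isomer of the product A (K = 200 L mol⁻¹, k = 0.0426 L mol⁻¹ s⁻¹)
    target + free catalyst ⇌ isomer of the product A + free catalyst, rate k4*[free catalyst]*[target] forward; the back reaction follows from the equilibrium constant (k = 402 L mol⁻¹ s⁻¹)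
    crystals ⇌ target, rate k5*(cs5 - [target]) while solid is left; crystals form when [target] > cs5 (solubility = 44.0 mM, k = 0.928 s⁻¹)
    partner + free catalyst → spent catalyst (k = 0.609 L mol⁻¹ s⁻¹)

The forecast's earliest ratio is higher than the flask's, while its other two stand within the tolerance. Now take a neighbouring flask, the same but with 0.26 M of partner. Carried from eta, the slope gives a margin of 0.341, a ratio of 1.41, still for isomer of the product A. That neighbour gives 1.47, a margin of 0.385, with isomer of the product A at 35.5 % against 24.1 % of target at 4.00 min.

The earlier runs and the new flask come from a simulation with made-up constants, and the scatter is random.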